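## Retrosynthetic overview

1. Cassyformin is reached last by methanolysis of two aryl pivalates, preceded by a Wittig two-carbon extension of a C5 aldehyde on the dihydrobenzofuran.
2. Key disconnection: the C3–C3a bond of the dihydrofuran ring (ring C) and the C–O bond of the CH2OH group are made in one radical step. The aryl radical from an o-iodoaryl (R)-1-arylallyl ether closes 5-exo, the resulting primary radical is captured by O2, and the ether stereocentre (future C2) sets C3 trans.
3. The (R)-ether comes from Mitsunobu inversion of an (S)-1-arylallyl alcohol with 5-iodovanillin; the alcohol comes from catalytic asymmetric vinylzinc addition to bis-pivaloylated 5-hydroxyvanillin.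
4. Both benzene rings (ring A of the benzofuran, ring B pendant) come from one intermediate, 5-iodovanillin, made from catechol via guaiacol and vanillin.
5. Ring order: rings A and B are bought as catechol; ring C is the only ring formed, in the radical step.

Assumption: the target is the trans (2R,3S) isomer encoded by the SMILES, and reagents sold as solutions (aqueous glyoxylic acid, aqueous chloroacetaldehyde, vinylmagnesium bromide in THF) count as commercially available.

## Route

Step 1
Reactants: 1 catechol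
Product: 2 guaiacol (2-methoxyphenol)
Conditions: MeI (1.0 equiv), K2CO3 (1.0 equiv), acetone, reflux
Reagents that add atoms: iodomethane, CI
Why: Williamson mono-O-methylation of the catechol monoanion; guaiacol is separated from veratrole and unreacted catechol by base extraction and distillation.

Step 2
Reactants: 2 guaiacol; 3 glyoxylic acid
Product: 5 vanillin, via vanillylmandelic acid 4 (not isolated)
Conditions: 3 (50% aq), NaOH, H2O, 30 °C; then CuSO4 (cat.), air, NaOH, 95 °C; H2SO4
Reagents that add atoms: none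
Why: Glyoxylate hydroxyalkylates the guaiacolate para to the phenoxide oxygen (electrophilic aromatic substitution) to give mandelate 4, whose Cu-catalysed aerobic oxidative decarboxylation leaves the aldehyde (the glyoxylic acid process for vanillin).

Step 3
Reactants: 5 vanillin
Product: 6 5-iodovanillin (4-hydroxy-3-iodo-5-methoxybenzaldehyde)
Conditions: NIS (1.05 equiv), CF3CO2H (cat.), MeCN, rt
Reagents that add atoms: N-iodosuccinimide, O=C1CCC(=O)N1I
Why: Electrophilic aromatic iodination goes to the only open position ortho to the free phenol, the para position being blocked by the formyl group.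

Step 4
Reactants: 6 5-iodovanillin
Product: 7 5-hydroxyvanillin (3,4-dihydroxy-5-methoxybenzaldehyde)
Conditions: NaOH (aq), CuSO4 (cat.), reflux, N2; then HCl
Reagents that add atoms: sodium hydroxide, [Na+].[OH-]
Why: Cu-catalysed Ullmann-type hydroxylation of the aryl iodide, assisted by the ortho phenoxide; the phenoxide form of the aldehyde resists Cannizzaro reaction.

Step 5
Reactants: 7 5-hydroxyvanillin
Product: 8 3-methoxy-4,5-bis(pivaloyloxy)benzaldehyde
Conditions: PivCl (2.4 equiv), Et3N, DMAP (cat.), CH2Cl2, 0 °C → rt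
Reagents that add atoms: pivaloyl chloride, CC(C)(C)C(=O)Cl
Why: DMAP-catalysed O-acylation of both phenols; pivalates survive organozinc, Mitsunobu, tin-radical and Wittig conditions, keep ring B electron-poor (which disfavours benzylic ionisation in step 7), and come off by mild methanolysis.

Step 6
Reactants: 8 3-methoxy-4,5-bis(pivaloyloxy)benzaldehyde; 9 vinylmagnesium bromide
Product: 11 (S)-1-[3-methoxy-4,5-bis(pivaloyloxy)phenyl]prop-2-en-1-ol, via divinylzinc 10 (not isolated)
Conditions: 9 (3 equiv), ZnCl2 (1.5 equiv), Et2O, 0 °C, then 1,4-dioxane and filtration of the magnesium salts; (−)-DAIB [(2S)-3-exo-(dimethylamino)isoborneol, 5 mol%], 8, toluene, 0 °C; aq NH4Cl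
Reagents that add atoms: none
Why: Amino-alkoxide-catalysed asymmetric organozinc addition (Noyori type) transfers a vinyl group to the Si face of the aldehyde and sets the (S) carbinol centre, while the aryl esters are inert to the diorganozinc.

Step 7
Reactants: 11 (S)-1-[3-methoxy-4,5-bis(pivaloyloxy)phenyl]prop-2-en-1-ol; 6 5-iodovanillin
Product: 12 3-iodo-5-methoxy-4-{[(1R)-1-[3-methoxy-4,5-bis(pivaloyloxy)phenyl]prop-2-en-1-yl]oxy}benzaldehyde
Conditions: PPh3, DIAD, toluene, 0 °C → rt
Reagents that add atoms: none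
Why: Mitsunobu etherification of the acidic phenol (pKa about 7) by SN2 displacement of the alkoxyphosphonium ion with inversion, turning the (S)-alcohol into the (R)-ether; the electron-poor bis(acyloxy)aryl ring and the non-polar solvent suppress ionisation.

Step 8
Reactants: 12 3-iodo-5-methoxy-4-{[(1R)-1-[3-methoxy-4,5-bis(pivaloyloxy)phenyl]prop-2-en-1-yl]oxy}benzaldehyde
Product: 14 (2R,3S)-3-(hydroxymethyl)-7-methoxy-2-[3-methoxy-4,5-bis(pivaloyloxy)phenyl]-2,3-dihydro-1-benzofuran-5-carbaldehyde, via hydroperoxide 13 (not isolated)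
Conditions: Bu3SnH (2 equiv, syringe pump), Et3B (cat.), dry air sparge, toluene (0.01 M), 0 °C; then PPh3, rt
Reagents that add atoms: dioxygen, O=O
Why: Oxygenative radical cyclisation: the tin radical abstracts iodine, the aryl radical closes 5-exo-trig onto the vinyl group through a chair-like transition state with the ring B aryl group pseudo-equatorial (C3–C3a forms trans to it, so (2R) relays to (3S)), and O2 captures the primary radical faster than Bu3SnH reduction or neophyl rearrangement to give hydroperoxide 13, which PPh3 reduces to the alcohol.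

Step 9
Reactants: 14 (2R,3S)-3-(hydroxymethyl)-7-methoxy-2-[3-methoxy-4,5-bis(pivaloyloxy)phenyl]-2,3-dihydro-1-benzofuran-5-carbaldehyde; 15 chloroacetaldehyde
Product: 18 (E)-3-{(2R,3S)-3-(hydroxymethyl)-7-methoxy-2-[3-methoxy-4,5-bis(pivaloyloxy)phenyl]-2,3-dihydro-1-benzofuran-5-yl}prop-2-enal, via phosphonium chloride 16 (not isolated), via formyl ylide 17 (not isolated)
Conditions: 15 (50% aq, 1.2 equiv), PPh3 (1.25 equiv), CHCl3, reflux; aq Na2CO3, rt, organic layer dried and switched to toluene; then 14, 80 °C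
Reagents that add atoms: none
Why: Wittig olefination with the stabilised formyl ylide made from 15 and PPh3 converts the aryl aldehyde into the (E)-enal without touching the free alcohol, the aryl esters or the stereocentres.

Step 10
Reactants: 18 (E)-3-{(2R,3S)-3-(hydroxymethyl)-7-methoxy-2-[3-methoxy-4,5-bis(pivaloyloxy)phenyl]-2,3-dihydro-1-benzofuran-5-yl}prop-2-enal
Product: 19 cassyformin
Conditions: K2CO3 (cat.), MeOH/THF, rt, argon; aq NH4Cl
Reagents that add atoms: none
Why: Base-catalysed methanolysis (transesterification) of the two aryl pivalates, which are far more labile than alkyl esters, frees the catechol at room temperature without affecting the enal, the benzylic ether or either stereocentre.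

## Compound list

1 | catechol (benzene-1,2-diol) | Oc1ccccc1O | starting material
2 | guaiacol (2-methoxyphenol) | COc1ccccc1O | intermediate
3 | glyoxylic acid | O=CC(=O)O | starting material
4 | vanillylmandelic acid [2-hydroxy-2-(4-hydroxy-3-methoxyphenyl)acetic acid, racemic] | COc1cc(C(O)C(=O)O)ccc1O | intermediate
5 | vanillin (4-hydroxy-3-methoxybenzaldehyde) | COc1cc(C=O)ccc1O | intermediate
6 | 5-iodovanillin (4-hydroxy-3-iodo-5-methoxybenzaldehyde) | COc1cc(C=O)cc(I)c1O | intermediate
7 | 5-hydroxyvanillin (3,4-dihydroxy-5-methoxybenzaldehyde) | COc1cc(C=O)cc(O)c1O | intermediate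
8 | 3-methoxy-4,5-bis(pivaloyloxy)benzaldehyde | COc1cc(C=O)cc(OC(=O)C(C)(C)C)c1OC(=O)C(C)(C)C | intermediate
9 | vinylmagnesium bromide | C=C[Mg]Br | starting material
10 | divinylzinc | C=C[Zn]C=C | intermediate
11 | (S)-1-[3-methoxy-4,5-bis(pivaloyloxy)phenyl]prop-2-en-1-ol | C=C[C@H](O)c1cc(OC)c(OC(=O)C(C)(C)C)c(OC(=O)C(C)(C)C)c1 | intermediate
12 | 3-iodo-5-methoxy-4-{[(1R)-1-[3-methoxy-4,5-bis(pivaloyloxy)phenyl]prop-2-en-1-yl]oxy}benzaldehyde | C=C[C@@H](Oc1c(I)cc(C=O)cc1OC)c1cc(OC)c(OC(=O)C(C)(C)C)c(OC(=O)C(C)(C)C)c1 | intermediate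
13 | (2R,3S)-3-(hydroperoxymethyl)-7-methoxy-2-[3-methoxy-4,5-bis(pivaloyloxy)phenyl]-2,3-dihydro-1-benzofuran-5-carbaldehyde | COc1cc([C@@H]2Oc3c(OC)cc(C=O)cc3[C@H]2COO)cc(OC(=O)C(C)(C)C)c1OC(=O)C(C)(C)C | intermediate
14 | (2R,3S)-3-(hydroxymethyl)-7-methoxy-2-[3-methoxy-4,5-bis(pivaloyloxy)phenyl]-2,3-dihydro-1-benzofuran-5-carbaldehyde | COc1cc([C@@H]2Oc3c(OC)cc(C=O)cc3[C@H]2CO)cc(OC(=O)C(C)(C)C)c1OC(=O)C(C)(C)C | intermediate
15 | chloroacetaldehyde | O=CCCl | starting material
16 | (formylmethyl)triphenylphosphonium chloride | O=CC[P+](c1ccccc1)(c1ccccc1)c1ccccc1.[Cl-] | intermediate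
17 | (triphenylphosphoranylidene)acetaldehyde | O=CC=P(c1ccccc1)(c1ccccc1)c1ccccc1 | intermediate
18 | (E)-3-{(2R,3S)-3-(hydroxymethyl)-7-methoxy-2-[3-methoxy-4,5-bis(pivaloyloxy)phenyl]-2,3-dihydro-1-benzofuran-5-yl}prop-2-enal | COc1cc([C@@H]2Oc3c(OC)cc(/C=C/C=O)cc3[C@H]2CO)cc(OC(=O)C(C)(C)C)c1OC(=O)C(C)(C)C | intermediate
19 | cassyformin, (E)-3-[(2R,3S)-2-(3,4-dihydroxy-5-methoxyphenyl)-3-(hydroxymethyl)-7-methoxy-2,3-dihydro-1-benzofuran-5-yl]prop-2-enal | COc1cc([C@@H]2Oc3c(OC)cc(/C=C/C=O)cc3[C@H]2CO)cc(O)c1O | target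

## Step count and risk

Total step count: 10. Longest linear sequence: 10 (steps 1 to 10 in one line; compound 6 is used in steps 4 and 7).

The three steps most likely to fail are steps 8, 7 and 6.

Step 8 (radical cyclisation with aerobic capture). The trans:cis ratio may be modest (about 5:1 or better is expected at 0 °C), and capture by O2 has to beat reduction and neophyl ring expansion. If it disappoints, the route leaves at 12. Bu3SnH (slow addition) with an excess of TEMPO in benzene at 70 °C closes the same 5-exo ring but caps the primary radical as the alkoxyamine (2R,3S)-7-methoxy-2-[3-methoxy-4,5-bis(pivaloyloxy)phenyl]-3-{[(2,2,6,6-tetramethylpiperidin-1-yl)oxy]methyl}-2,3-dihydro-1-benzofuran-5-carbaldehyde F1. F1 is stable and can be freed of the cis isomer by chromatography. Its N–O bond is then cleaved with Zn in AcOH/THF/H2O at 50 °C, and the route is rejoined at 14.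

Step 7 (Mitsunobu). The hindered 2,6-disubstituted phenol may attack the allyl terminus (SN2′, linear ether), or the ee may erode. The ether is then made under catalyst control, setting out from 8 and skipping steps 6 and 7. Wittig reaction of 8 with ylide 17 gives (E)-3-[3-methoxy-4,5-bis(pivaloyloxy)phenyl]prop-2-enal F2. Reduction with NaBH4 and CeCl3·7H2O in MeOH at 0 °C gives (E)-3-[3-methoxy-4,5-bis(pivaloyloxy)phenyl]prop-2-en-1-ol F3. ClCO2Me and pyridine give methyl (E)-3-[3-methoxy-4,5-bis(pivaloyloxy)phenyl]prop-2-en-1-yl carbonate F4. Allylic etherification of F4 with the sodium phenoxide of 6, catalysed by [Ir(cod)Cl]2 and the (Ra,R,R) Feringa-type phosphoramidite (binaphthol-based, N,N-bis(1-phenylethyl); the mirror-image ligand if the sense of induction proves opposite) in THF at 50 °C, gives the branched (R)-ether and comes back to the route at 12.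

Step 6 (asymmetric vinyl transfer). The ee may fall short of what a single-enantiomer target needs (about 90% is expected). In that case 8 is treated with 9 itself in THF at −78 °C to give racemic 1-[3-methoxy-4,5-bis(pivaloyloxy)phenyl]prop-2-en-1-ol F5. F5 is resolved by Sharpless kinetic resolution (Ti(OiPr)4, L-(+)-diisopropyl tartrate, t-BuOOH, 4 Å molecular sieves, CH2Cl2, −20 °C). The (R)-enantiomer is consumed as the epoxy alcohol (S)-[3-methoxy-4,5-bis(pivaloyloxy)phenyl][(R)-oxiran-2-yl]methanol F6. The unreacted (S)-alcohol is recovered in high ee (at most 50% yield) and rejoins the route at 11.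

## Further compounds

F1 | step 8 | (2R,3S)-7-methoxy-2-[3-methoxy-4,5-bis(pivaloyloxy)phenyl]-3-{[(2,2,6,6-tetramethylpiperidin-1-yl)oxy]methyl}-2,3-dihydro-1-benzofuran-5-carbaldehyde | COc1cc([C@@H]2Oc3c(OC)cc(C=O)cc3[C@H]2CON4C(C)(C)CCCC4(C)C)cc(OC(=O)C(C)(C)C)c1OC(=O)C(C)(C)C
F2 | step 7 | (E)-3-[3-methoxy-4,5-bis(pivaloyloxy)phenyl]prop-2-enal | COc1cc(/C=C/C=O)cc(OC(=O)C(C)(C)C)c1OC(=O)C(C)(C)C
F3 | step 7 | (E)-3-[3-methoxy-4,5-bis(pivaloyloxy)phenyl]prop-2-en-1-ol | COc1cc(/C=C/CO)cc(OC(=O)C(C)(C)C)c1OC(=O)C(C)(C)C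
F4 | step 7 | methyl (E)-3-[3-methoxy-4,5-bis(pivaloyloxy)phenyl]prop-2-en-1-yl carbonate | COC(=O)OC/C=C/c1cc(OC)c(OC(=O)C(C)(C)C)c(OC(=O)C(C)(C)C)c1
F5 | step 6 | racemic 1-[3-methoxy-4,5-bis(pivaloyloxy)phenyl]prop-2-en-1-ol | C=CC(O)c1cc(OC)c(OC(=O)C(C)(C)C)c(OC(=O)C(C)(C)C)c1
F6 | step 6 | (S)-[3-methoxy-4,5-bis(pivaloyloxy)phenyl][(R)-oxiran-2-yl]methanol | O[C@@H](c1cc(OC)c(OC(=O)C(C)(C)C)c(OC(=O)C(C)(C)C)c1)[C@H]2CO2
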